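**Plan**
Isocryptomerin is read as two flavones joined by a diaryl ether: unit 1 is the 7-methoxyflavone carrying the ether oxygen at C6, and unit 2 is the 5,7-dihydroxyflavone whose ring B carries that oxygen. Flavone numbering is used for both.
Retrosynthesis: ring C of unit 2 is cut at O1–C2 and C2–C3 (chalcone, then aldehyde plus acetophenone). Ring C of unit 1 is then cut at O1–C8a, C4–C4a and O1–C2 (aryne plus arylpropiolic acid). The C6–O–aryl bond is cut last (SNAr).
Enabling feature: in ring A of unit 1, O1 (on C8a) and the carbonyl carbon C4 (on C4a) sit on adjacent carbons, and C4a is flanked by the C5 oxygen. A 3-alkoxyaryne delivers exactly this pattern when an oxygen nucleophile enters at its far carbon and an acyl group at its near carbon. Equal methoxy groups at C5 and C7 make the ring A phenol mirror-symmetric.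
Forward: the diaryl ether is made first and ring A is armed as an ortho-silylaryl triflate. Ring C of unit 1 closes in the aryne step and ring C of unit 2 closes by oxidative chalcone cyclisation. BCl3 then frees four phenols and distinguishes the C5 from the C7 methyl ether by chelation to C4=O.
Stereochemistry: the target has no stereocentre. The only stereo-element on the way, the E-alkene of the chalcone, is thermodynamic and is consumed.

Key step: step 9

Remark on the chemistry: the directing carbamate is the N,N-diethyl type because it must first survive K2CO3 at 120 °C as a protecting group. A carbamate with an N–H would fragment there.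

Step 1
Reactants: 1 2,6-dimethoxy-1,4-benzoquinone
Product: 2 2,6-dimethoxybenzene-1,4-diol
Conditions: Na2S2O4, H2O/EtOAc, rt, Ar
Reagents that add atoms: none
Why: Reduction of a benzoquinone to its hydroquinone with Na2S2O4 is fast in a two-phase medium and leaves both methyl ethers untouched.

Step 2
Reactants: 2 2,6-dimethoxybenzene-1,4-diol
Product: 3 4-hydroxy-3,5-dimethoxyphenyl N,N-diethylcarbamate
Conditions: NaH (1.0 equiv), THF, 0 °C; Et2NCOCl (1.0 equiv), 0 to 50 °C, Ar
Reagents that add atoms: N,N-diethylcarbamoyl chloride, CCN(CC)C(=O)Cl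
Why: In this O-carbamoylation of a monophenoxide, one equivalent of NaH removes the more acidic proton of the hydroxyl meta to both methoxy groups, which is also the unhindered one, so the hydroxyl flanked by two methoxy groups stays free.

Step 3
Reactants: 3 4-hydroxy-3,5-dimethoxyphenyl N,N-diethylcarbamate; 4 4-fluorobenzaldehyde
Product: 5 4-(4-formylphenoxy)-3,5-dimethoxyphenyl N,N-diethylcarbamate
Conditions: K2CO3, dry DMF, 120 °C, Ar
Reagents that add atoms: none
Why: In this nucleophilic aromatic substitution by addition–elimination, the para-formyl group activates the fluoride towards the hindered phenoxide, and the tertiary carbamate is inert to K2CO3 in dry DMF.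

Step 4
Reactants: 5 4-(4-formylphenoxy)-3,5-dimethoxyphenyl N,N-diethylcarbamate
Product: 6 4-[4-(1,3-dioxolan-2-yl)phenoxy]-3,5-dimethoxyphenyl N,N-diethylcarbamate
Conditions: ethylene glycol, p-TsOH (cat.), toluene, reflux, azeotropic removal of water
Reagents that add atoms: ethylene glycol, OCCO
Why: Acid-catalysed acetalisation masks the aldehyde against the organolithium, hydride and aryne chemistry that follows, and the aryl carbamate tolerates it.

Step 5
Reactants: 6 4-[4-(1,3-dioxolan-2-yl)phenoxy]-3,5-dimethoxyphenyl N,N-diethylcarbamate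
Product: 8 4-[4-(1,3-dioxolan-2-yl)phenoxy]-3,5-dimethoxy-2-(trimethylsilyl)phenyl N,N-diethylcarbamate, via 2-lithiated carbamate 7 (not isolated)
Conditions: s-BuLi, TMEDA, THF, −78 °C; then Me3SiCl, −78 °C to rt
Reagents that add atoms: chlorotrimethylsilane, C[Si](C)(C)Cl
Why: In this directed ortho-metalation the C–H between the carbamate and a methoxy group is acidified by both directing groups, the two such positions are equivalent by the mirror plane of the ring, and silylation at −78 °C outruns the anionic ortho-Fries shift.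

Step 6
Reactants: 8 4-[4-(1,3-dioxolan-2-yl)phenoxy]-3,5-dimethoxy-2-(trimethylsilyl)phenyl N,N-diethylcarbamate
Product: 9 4-[4-(1,3-dioxolan-2-yl)phenoxy]-3,5-dimethoxy-2-(trimethylsilyl)phenol
Conditions: LiAlH4, THF, 0 to 50 °C; Na2SO4·10H2O quench; crude product carried on without chromatography
Reagents that add atoms: none
Why: Reductive cleavage of an aryl carbamate proceeds by hydride addition to the carbonyl and expulsion of phenoxide, the acetal, the aryl ethers and the C–Si bond are inert to LiAlH4, and the neutral quench avoids protodesilylation.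

Step 7
Reactants: 9 4-[4-(1,3-dioxolan-2-yl)phenoxy]-3,5-dimethoxy-2-(trimethylsilyl)phenol
Product: 10 4-[4-(1,3-dioxolan-2-yl)phenoxy]-3,5-dimethoxy-2-(trimethylsilyl)phenyl trifluoromethanesulfonate
Conditions: PhNTf2, DBU, MeCN, rt
Reagents that add atoms: N-phenylbis(trifluoromethanesulfonimide), O=S(=O)(N(c1ccccc1)S(=O)(=O)C(F)(F)F)C(F)(F)F
Why: Phenol triflation with a mild triflyl-transfer reagent under amine base keeps the medium free of acid, which spares the acetal and the electron-rich aryl–silicon bond.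

Step 8
Reactants: 11 1-(benzyloxy)-4-ethynylbenzene
Product: 13 3-[4-(benzyloxy)phenyl]propiolic acid, via lithium acetylide 12 (not isolated)
Conditions: n-BuLi, THF, −78 °C; CO2; then 1 M HCl
Reagents that add atoms: carbon dioxide, O=C=O
Why: Carboxylation of a lithium acetylide with CO2 is the standard entry to arylpropiolic acids, and the benzyl ether is inert to it.

Step 9
Reactants: 10 4-[4-(1,3-dioxolan-2-yl)phenoxy]-3,5-dimethoxy-2-(trimethylsilyl)phenyl trifluoromethanesulfonate; 13 3-[4-(benzyloxy)phenyl]propiolic acid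
Product: 16 2-[4-(benzyloxy)phenyl]-6-[4-(1,3-dioxolan-2-yl)phenoxy]-5,7-dimethoxy-4H-chromen-4-one, via aryne 14 (not isolated), via ortho-hydroxyaryl ynone 15 (not isolated)
Conditions: CsF (4 equiv), 10 (1.5 equiv), THF (ca. 0.02 M), 125 °C, sealed vessel
Reagents that add atoms: none
Why: Fluoride attacks silicon in 10 and triflate leaves to give aryne 14 (C4a≡C8a), the carboxylate oxygen of 13 adds to C8a, and the C4a aryl anion, held beside the new ester, attacks its carbonyl through a strained four-membered alkoxide that collapses with oxygen-to-carbon acyl transfer to the phenoxide of ynone 15. That phenoxide adds to the β-carbon of the ynone and protonation completes the pyranone, so O1–C8a, C4a–C4 and O1–C2 all form in one operation. The closest known reaction type is the intermolecular C–O insertion of arynes into carboxylic acids under CsF in hot THF, which with arylpropiolic acids is known to run on to flavones. The single ring closed is ring C of unit 1, by 6-endo-dig oxa-Michael addition, which aprotic fluoride media favour over the 5-exo-dig path. No stereocentre is created. The selectivity needed, oxygen at C8a and acyl at C4a, is secured by the C5 methoxy group, whose inductive pull widens the angle at the far aryne carbon and stabilises the developing charge at C4a, while high dilution in a hot aprotic solvent favours acyl transfer over protonation of the aryl anion.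

Step 10
Reactants: 16 2-[4-(benzyloxy)phenyl]-6-[4-(1,3-dioxolan-2-yl)phenoxy]-5,7-dimethoxy-4H-chromen-4-one
Product: 17 4-({2-[4-(benzyloxy)phenyl]-5,7-dimethoxy-4-oxo-4H-chromen-6-yl}oxy)benzaldehyde
Conditions: 1 M HCl, THF, rt
Reagents that add atoms: water, O
Why: Acid-catalysed acetal hydrolysis frees the aldehyde, and the flavone, the benzyl ether and the methyl ethers tolerate dilute acid at room temperature.

Step 11
Reactants: 18 2',4',6'-trihydroxyacetophenone
Product: 19 1-[2,4-bis(benzyloxy)-6-hydroxyphenyl]ethanone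
Conditions: BnBr (2.1 equiv), K2CO3, DMF, 60 °C
Reagents that add atoms: benzyl bromide, BrCc1ccccc1
Why: Williamson etherification with two equivalents of benzyl bromide stops at the dibenzyl ether because the last hydroxyl is locked in a hydrogen bond to the acetyl carbonyl and is the least nucleophilic.

Step 12
Reactants: 17 4-({2-[4-(benzyloxy)phenyl]-5,7-dimethoxy-4-oxo-4H-chromen-6-yl}oxy)benzaldehyde; 19 1-[2,4-bis(benzyloxy)-6-hydroxyphenyl]ethanone
Product: 20 (E)-1-[2,4-bis(benzyloxy)-6-hydroxyphenyl]-3-[4-({2-[4-(benzyloxy)phenyl]-5,7-dimethoxy-4-oxo-4H-chromen-6-yl}oxy)phenyl]prop-2-en-1-one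
Conditions: KOH (50% aq.), EtOH–THF, rt, Ar; then dilute HCl
Reagents that add atoms: none
Why: Claisen–Schmidt condensation (aldol addition, then E1cB dehydration) of the non-enolisable aldehyde with the methyl ketone gives the conjugated enone, whose E geometry is the thermodynamic outcome.

Step 13
Reactants: 20 (E)-1-[2,4-bis(benzyloxy)-6-hydroxyphenyl]-3-[4-({2-[4-(benzyloxy)phenyl]-5,7-dimethoxy-4-oxo-4H-chromen-6-yl}oxy)phenyl]prop-2-en-1-one
Product: 21 6-{4-[5,7-bis(benzyloxy)-4-oxo-4H-chromen-2-yl]phenoxy}-2-[4-(benzyloxy)phenyl]-5,7-dimethoxy-4H-chromen-4-one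
Conditions: I2 (10 mol %), DMSO, 130 °C
Reagents that add atoms: none
Why: The iodine-catalysed oxidative cyclisation of a 2'-hydroxychalcone (oxa-Michael closure, α-iodination and loss of hydrogen iodide, with DMSO as terminal oxidant) is the standard chalcone-to-flavone conversion and leaves ethers and the existing flavone alone.

Step 14
Reactants: 21 6-{4-[5,7-bis(benzyloxy)-4-oxo-4H-chromen-2-yl]phenoxy}-2-[4-(benzyloxy)phenyl]-5,7-dimethoxy-4H-chromen-4-one
Product: 22 isocryptomerin
Conditions: BCl3 (excess), pentamethylbenzene, CH2Cl2, −78 °C to rt; then 1 M HCl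
Reagents that add atoms: none
Why: In this Lewis-acid ether cleavage BCl3 removes the three benzyl ethers while pentamethylbenzene traps the benzyl cations, and it cleaves only the methyl ether whose oxygen can chelate boron together with C4=O (5-OMe of unit 1), leaving the 7-OMe and the diaryl ether intact.

**Compound list**
1 | 2,6-dimethoxy-1,4-benzoquinone | COC1=CC(=O)C=C(OC)C1=O | starting material
2 | 2,6-dimethoxybenzene-1,4-diol | COc1cc(O)cc(OC)c1O | intermediate
3 | 4-hydroxy-3,5-dimethoxyphenyl N,N-diethylcarbamate | CCN(CC)C(=O)Oc1cc(OC)c(O)c(OC)c1 | intermediate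
4 | 4-fluorobenzaldehyde | O=Cc1ccc(F)cc1 | starting material
5 | 4-(4-formylphenoxy)-3,5-dimethoxyphenyl N,N-diethylcarbamate | CCN(CC)C(=O)Oc1cc(OC)c(Oc2ccc(C=O)cc2)c(OC)c1 | intermediate
6 | 4-[4-(1,3-dioxolan-2-yl)phenoxy]-3,5-dimethoxyphenyl N,N-diethylcarbamate | CCN(CC)C(=O)Oc1cc(OC)c(Oc2ccc(cc2)C2OCCO2)c(OC)c1 | intermediate
7 | 2-lithio derivative of 6 (lithium between carbamate and methoxy) | CCN(CC)C(=O)Oc1cc(OC)c(Oc2ccc(cc2)C2OCCO2)c(OC)c1[Li] | intermediate
8 | 4-[4-(1,3-dioxolan-2-yl)phenoxy]-3,5-dimethoxy-2-(trimethylsilyl)phenyl N,N-diethylcarbamate | CCN(CC)C(=O)Oc1cc(OC)c(Oc2ccc(cc2)C2OCCO2)c(OC)c1[Si](C)(C)C | intermediate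
9 | 4-[4-(1,3-dioxolan-2-yl)phenoxy]-3,5-dimethoxy-2-(trimethylsilyl)phenol | COc1cc(O)c([Si](C)(C)C)c(OC)c1Oc1ccc(cc1)C1OCCO1 | intermediate
10 | 4-[4-(1,3-dioxolan-2-yl)phenoxy]-3,5-dimethoxy-2-(trimethylsilyl)phenyl trifluoromethanesulfonate | COc1cc(OS(=O)(=O)C(F)(F)F)c([Si](C)(C)C)c(OC)c1Oc1ccc(cc1)C1OCCO1 | intermediate
11 | 1-(benzyloxy)-4-ethynylbenzene | C#Cc1ccc(OCc2ccccc2)cc1 | starting material
12 | lithium [4-(benzyloxy)phenyl]acetylide | [Li]C#Cc1ccc(OCc2ccccc2)cc1 | intermediate
13 | 3-[4-(benzyloxy)phenyl]propiolic acid | OC(=O)C#Cc1ccc(OCc2ccccc2)cc1 | intermediate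
14 | 4-[4-(1,3-dioxolan-2-yl)phenoxy]-3,5-dimethoxybenzyne (1,2-didehydrobenzene numbering) | COC1=CC#CC(OC)=C1Oc1ccc(cc1)C1OCCO1 | intermediate
15 | 3-[4-(benzyloxy)phenyl]-1-{3-[4-(1,3-dioxolan-2-yl)phenoxy]-6-hydroxy-2,4-dimethoxyphenyl}prop-2-yn-1-one | COc1cc(O)c(C(=O)C#Cc2ccc(OCc3ccccc3)cc2)c(OC)c1Oc1ccc(cc1)C1OCCO1 | intermediate
16 | 2-[4-(benzyloxy)phenyl]-6-[4-(1,3-dioxolan-2-yl)phenoxy]-5,7-dimethoxy-4H-chromen-4-one | COc1cc2oc(-c3ccc(OCc4ccccc4)cc3)cc(=O)c2c(OC)c1Oc1ccc(cc1)C1OCCO1 | intermediate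
17 | 4-({2-[4-(benzyloxy)phenyl]-5,7-dimethoxy-4-oxo-4H-chromen-6-yl}oxy)benzaldehyde | COc1cc2oc(-c3ccc(OCc4ccccc4)cc3)cc(=O)c2c(OC)c1Oc1ccc(C=O)cc1 | intermediate
18 | 2',4',6'-trihydroxyacetophenone | CC(=O)c1c(O)cc(O)cc1O | starting material
19 | 1-[2,4-bis(benzyloxy)-6-hydroxyphenyl]ethanone | CC(=O)c1c(O)cc(OCc2ccccc2)cc1OCc1ccccc1 | intermediate
20 | (E)-1-[2,4-bis(benzyloxy)-6-hydroxyphenyl]-3-[4-({2-[4-(benzyloxy)phenyl]-5,7-dimethoxy-4-oxo-4H-chromen-6-yl}oxy)phenyl]prop-2-en-1-one | COc1cc2oc(-c3ccc(OCc4ccccc4)cc3)cc(=O)c2c(OC)c1Oc1ccc(/C=C/C(=O)c2c(O)cc(OCc3ccccc3)cc2OCc2ccccc2)cc1 | intermediate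
21 | 6-{4-[5,7-bis(benzyloxy)-4-oxo-4H-chromen-2-yl]phenoxy}-2-[4-(benzyloxy)phenyl]-5,7-dimethoxy-4H-chromen-4-one | COc1cc2oc(-c3ccc(OCc4ccccc4)cc3)cc(=O)c2c(OC)c1Oc1ccc(-c2cc(=O)c3c(OCc4ccccc4)cc(OCc4ccccc4)cc3o2)cc1 | intermediate
22 | isocryptomerin, 6-[4-(5,7-dihydroxy-4-oxo-4H-chromen-2-yl)phenoxy]-5-hydroxy-2-(4-hydroxyphenyl)-7-methoxy-4H-chromen-4-one | COc1cc2oc(-c3ccc(O)cc3)cc(=O)c2c(O)c1Oc1ccc(-c2cc(=O)c3c(O)cc(O)cc3o2)cc1 | target

Total step count: 14. Longest linear sequence: 12 (steps 1–7, 9, 10, 12, 13, 14).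

**Steps most likely to fail**

Step 9. The C4a aryl anion may be protonated by the acid before the acyl group migrates, which gives plain O-arylation. The propiolate may also lose CO2 at 125 °C, or the final closure may drift to the 5-exo mode. The fallback sets out from 9 and comes back at 16. ipso-Iododesilylation of 9 with N-iodosuccinimide in MeCN at 0 °C should give 4-[4-(1,3-dioxolan-2-yl)phenoxy]-2-iodo-3,5-dimethoxyphenol F1. A palladium-catalysed carbonylative Sonogashira annulation of F1 with alkyne 11 (PdCl2(dppf), CO 20 bar, Et2NH, 120 °C) then builds ynone 15 in the flask. The amine medium is known to steer its closure to the six-membered ring, which gives 16.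

Step 6. The silicon-bearing carbon is ortho, ortho and para to three oxygen donors, so the trimethylsilyl group may be lost by protodesilylation during quench or handling of the free phenol. Hydride attack on the flanked carbamate may also be slow. The fallback sets out from 6 and comes back at 10.
- LiAlH4 in THF cleaves the unhindered carbamate of 6 to 4-[4-(1,3-dioxolan-2-yl)phenoxy]-3,5-dimethoxyphenol F2.
- One equivalent of N-bromosuccinimide in MeCN at 0 °C in the dark gives 2-bromo-4-[4-(1,3-dioxolan-2-yl)phenoxy]-3,5-dimethoxyphenol F3. Only one monobromide is possible, by symmetry.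
- Hexamethyldisilazane in THF at 70 °C gives {2-bromo-4-[4-(1,3-dioxolan-2-yl)phenoxy]-3,5-dimethoxyphenoxy}trimethylsilane F4.
- n-BuLi in THF at −78 °C triggers bromine–lithium exchange and a retro-Brook shift of silicon from oxygen to carbon. This gives lithium 4-[4-(1,3-dioxolan-2-yl)phenoxy]-3,5-dimethoxy-2-(trimethylsilyl)phenolate F5, which is triflated in the same flask with Tf2O to 10. The silylphenol therefore never meets a proton source.

Step 12. Hydroxide may add to C2 of the pyranone of unit 1 and open the ring. Enolisation of the phenoxide-bearing ketone may also be so slow that the condensation stalls. The fallback sets out from 17 and comes back at 21, bypassing 20 and step 13.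
- Pinnick oxidation (NaClO2, NaH2PO4, 2-methyl-2-butene, t-BuOH–THF–H2O) gives 4-({2-[4-(benzyloxy)phenyl]-5,7-dimethoxy-4-oxo-4H-chromen-6-yl}oxy)benzoic acid F6.
- Steglich esterification with 19 (EDC, DMAP, CH2Cl2) gives 2-acetyl-3,5-bis(benzyloxy)phenyl 4-({2-[4-(benzyloxy)phenyl]-5,7-dimethoxy-4-oxo-4H-chromen-6-yl}oxy)benzoate F7.
- Baker–Venkataraman rearrangement with the non-nucleophilic base LiN(SiMe3)2 (THF, −78 to 0 °C) gives 1-[2,4-bis(benzyloxy)-6-hydroxyphenyl]-3-[4-({2-[4-(benzyloxy)phenyl]-5,7-dimethoxy-4-oxo-4H-chromen-6-yl}oxy)phenyl]propane-1,3-dione F8.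
- p-TsOH in toluene at 90 °C cyclodehydrates F8 to 21.

**Further compounds**
F1 | step 9 | 4-[4-(1,3-dioxolan-2-yl)phenoxy]-2-iodo-3,5-dimethoxyphenol | COc1cc(O)c(I)c(OC)c1Oc1ccc(cc1)C1OCCO1
F2 | step 6 | 4-[4-(1,3-dioxolan-2-yl)phenoxy]-3,5-dimethoxyphenol | COc1cc(O)cc(OC)c1Oc1ccc(cc1)C1OCCO1
F3 | step 6 | 2-bromo-4-[4-(1,3-dioxolan-2-yl)phenoxy]-3,5-dimethoxyphenol | COc1cc(O)c(Br)c(OC)c1Oc1ccc(cc1)C1OCCO1
F4 | step 6 | {2-bromo-4-[4-(1,3-dioxolan-2-yl)phenoxy]-3,5-dimethoxyphenoxy}trimethylsilane | COc1cc(O[Si](C)(C)C)c(Br)c(OC)c1Oc1ccc(cc1)C1OCCO1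
F5 | step 6 | lithium 4-[4-(1,3-dioxolan-2-yl)phenoxy]-3,5-dimethoxy-2-(trimethylsilyl)phenolate | COc1cc([O-])c([Si](C)(C)C)c(OC)c1Oc1ccc(cc1)C1OCCO1.[Li+]
F6 | step 12 | 4-({2-[4-(benzyloxy)phenyl]-5,7-dimethoxy-4-oxo-4H-chromen-6-yl}oxy)benzoic acid | COc1cc2oc(-c3ccc(OCc4ccccc4)cc3)cc(=O)c2c(OC)c1Oc1ccc(C(=O)O)cc1
F7 | step 12 | 2-acetyl-3,5-bis(benzyloxy)phenyl 4-({2-[4-(benzyloxy)phenyl]-5,7-dimethoxy-4-oxo-4H-chromen-6-yl}oxy)benzoate | COc1cc2oc(-c3ccc(OCc4ccccc4)cc3)cc(=O)c2c(OC)c1Oc1ccc(C(=O)Oc2cc(OCc3ccccc3)cc(OCc3ccccc3)c2C(C)=O)cc1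
F8 | step 12 | 1-[2,4-bis(benzyloxy)-6-hydroxyphenyl]-3-[4-({2-[4-(benzyloxy)phenyl]-5,7-dimethoxy-4-oxo-4H-chromen-6-yl}oxy)phenyl]propane-1,3-dione | COc1cc2oc(-c3ccc(OCc4ccccc4)cc3)cc(=O)c2c(OC)c1Oc1ccc(C(=O)CC(=O)c2c(O)cc(OCc3ccccc3)cc2OCc2ccccc2)cc1
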